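The plan cuts the target back to (+)-β-selinene and that hydrocarbon to acyclic (2E,6E)-farnesyl diphosphate. The fifteen skeletal carbons C1–C15 still follow the head-to-tail order of a farnesyl chain, wound into rings A and B, with C7 and C10 (and originally C5) in the natural eudesmane configuration. A class 1 sesquiterpene cyclase exploits this: in one operation it forms the C6–C7 and C5–C10 bonds, both rings and three stereocentres from an achiral diphosphate. Later steps only change oxidation levels: C12 becomes the methyl ester, C3 the β-angelate, and a final singlet-oxygen ene reaction, steered by the C14 methyl, installs the 5α-hydroperoxide and restores the C4=C15 alkene.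

Key step: step 3

Remark: eudesmane numbering is used (C14 angular methyl, C15 on C4, C11–C13 side chain); diphosphate 3 is drawn as the free acid but handled as its trisammonium salt, and the synthase is assumed to release the (4aR,7R,8aS) hydrocarbon, as plant enzymes of this type do.

Step 1
Reactants: 1 (2E,6E)-farnesol
Product: 2 (2E,6E)-farnesyl bromide
Conditions: PBr3, Et2O, −10 °C
Reagents that add atoms: phosphorus tribromide, BrP(Br)Br
Why: Bromination of a primary allylic alcohol through its phosphite ester (SN2 by bromide) is fast at low temperature and should keep both E alkenes and the primary position; the crude bromide is used at once.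

Step 2
Reactants: 2 (2E,6E)-farnesyl bromide
Product: 3 (2E,6E)-farnesyl diphosphate
Conditions: (Bu4N)3HP2O7, MeCN, rt; then Dowex 50WX8 (NH4+ form), aq NH4HCO3
Reagents that add atoms: tris(tetrabutylammonium) hydrogen diphosphate, CCCC[N+](CCCC)(CCCC)CCCC.CCCC[N+](CCCC)(CCCC)CCCC.CCCC[N+](CCCC)(CCCC)CCCC.OP(=O)([O-])OP(=O)([O-])[O-]
Why: SN2 displacement of the primary allylic bromide by the diphosphate trianion in acetonitrile (allylic diphosphorylation) should give the diphosphate monoester, which cation exchange turns into the water-soluble ammonium salt that the enzyme accepts.

Step 3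
Reactants: 3 (2E,6E)-farnesyl diphosphate
Product: 5 (+)-β-selinene, via enzyme-bound germacrene A 4 (not isolated)
Conditions: recombinant β-selinene synthase (class 1), MgCl2, HEPES buffer pH 7.5, DTT, glycerol, 30 °C, pentane overlay
Reagents that add atoms: none
Why: In the active site MgCl2-assisted loss of diphosphate gives the (2E,6E)-farnesyl cation, C7 of the C7=C11 alkene bonds to C6 (Markovnikov macrocyclisation, ten-membered ring, tertiary cation left on exocyclic C11) and loss of a C12/C13 proton leaves bound germacrene A 4. Protonation of C1 then generates the C10 cation, which is captured through C5 by the C4=C5 alkene in a transannular closure that divides the ten-membered ring into the six-membered rings A and B, and the resulting C4 cation loses a C15 proton. This is class 1 terpene synthase catalysis, an enzyme-templated cation–olefin polycyclisation for which β-selinene synthases are characterised; its closest abiotic relative is the acid-induced cyclisation of germacrene A to selinenes. C7 is set by the alkene face that the enzyme presents to C6, and C5 and C10 by anti addition across the two alkenes in a chair–chair conformer, which gives the trans ring fusion with the C14 methyl β and H-5 α. The selectivity required is threefold (coiling of the chain, face of bond formation, removal of the last proton from C15 and not from C3 or C5), and it is imposed by the shape of the pocket and the position of its base; the substrate itself secures only the E geometry of both trisubstituted alkenes, which places C14 and C15 correctly.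

Step 4
Reactants: 5 (+)-β-selinene
Product: 8 β-costol, via 12-lithio-β-selinene 6 (not isolated), via dimethyl β-selinen-12-ylboronate 7 (not isolated)
Conditions: n-BuLi, TMEDA, hexane, rt; B(OMe)3, THF, −78 °C to rt; then H2O2, aq NaOH, 0 °C
Reagents that add atoms: hydrogen peroxide, OO
Why: Kinetic allylic lithiation with n-BuLi·TMEDA favours the primary C12–H of the isopropenyl group over the ring methylene C3–H (CH3 > CH2 > CH), and borylation–oxidation of the symmetrical 2-substituted allyllithium can give only the C12 alcohol with the C11=C13 alkene kept.

Step 5
Reactants: 8 β-costol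
Product: 10 β-costic acid, via β-costal 9 (not isolated)
Conditions: TEMPO (cat.), PhI(OAc)2, CH2Cl2, rt; then NaClO2, NaH2PO4, 2-methyl-2-butene, t-BuOH/H2O, rt
Reagents that add atoms: sodium chlorite, [Na+].[O-]Cl=O
Why: Oxoammonium oxidation stops at the enal, and the Pinnick oxidation then converts the 2-substituted acrolein to the acid without touching either alkene, the scavenger removing HOCl.

Step 6
Reactants: 10 β-costic acid
Product: 11 methyl β-costate
Conditions: MeI, K2CO3, DMF, rt
Reagents that add atoms: iodomethane, CI
Why: SN2 O-alkylation of the carboxylate under mild base gives the methyl ester and avoids diazoalkanes, which add to acrylates.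

Step 7
Reactants: 11 methyl β-costate
Product: 12 methyl isocostate
Conditions: p-TsOH·H2O (cat.), toluene, 80 °C
Reagents that add atoms: none
Why: Acid-catalysed alkene isomerisation through the tertiary C4 cation moves the exocyclic double bond to the thermodynamically preferred tetrasubstituted C4=C5 position while the electron-poor acrylate is not protonated; the C5 stereocentre is given up here on purpose and rebuilt in step 11.

Step 8
Reactants: 12 methyl isocostate
Product: 13 methyl 3-oxoeudesma-4,11(13)-dien-12-oate
Conditions: CrO3, 3,5-dimethylpyrazole, CH2Cl2, −20 °C
Reagents that add atoms: chromium trioxide, O=[Cr](=O)=O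
Why: Allylic oxidation with the CrO3·3,5-dimethylpyrazole complex turns a ring methylene next to the tetrasubstituted alkene into the enone carbonyl, and C3 should be preferred because its axial α-hydrogen is exposed whereas the axial hydrogen at C6 lies under the C14 methyl and beside the C7 substituent.

Step 9
Reactants: 13 methyl 3-oxoeudesma-4,11(13)-dien-12-oate
Product: 14 methyl 3β-hydroxyeudesma-4,11(13)-dien-12-oate
Conditions: NaBH4, CeCl3·7H2O, MeOH, −78 °C
Reagents that add atoms: none
Why: Luche reduction gives 1,2-reduction of the enone only (the acrylate ester is left at −78 °C), and hydride adds axially from the α face, away from the axial C14 methyl, to give the equatorial 3β-alcohol.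

Step 10
Reactants: 14 methyl 3β-hydroxyeudesma-4,11(13)-dien-12-oate, 15 angelic acid
Product: 17 methyl 3β-angeloyloxyeudesma-4,11(13)-dien-12-oate, via angelic 2,4,6-trichlorobenzoic anhydride 16 (not isolated)
Conditions: 2,4,6-trichlorobenzoyl chloride, Et3N, toluene, rt; then 14, 80 °C
Reagents that add atoms: none
Why: Yamaguchi esterification through the mixed anhydride, run without a nucleophilic catalyst, acylates the alcohol at the less hindered angeloyl carbonyl with retention at C3 and should not isomerise the Z alkene to the tiglate.

Step 11
Reactants: 17 methyl 3β-angeloyloxyeudesma-4,11(13)-dien-12-oate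
Product: 18 methyl 3β-angeloyloxy-5α-hydroperoxyeudesma-4(15),11(13)-dien-12-oate
Conditions: O2, tetraphenylporphyrin (cat.), white LED, CH2Cl2, 0 °C
Reagents that add atoms: dioxygen (as singlet oxygen), O=O
Why: Schenck ene reaction of singlet oxygen with the electron-rich tetrasubstituted alkene (both conjugated esters are inert): attack on the α face, opposite the axial C14 methyl, forms the C5–O bond and takes a hydrogen from the C15 methyl, which sets the 5α-hydroperoxide and the C4=C15 alkene, while abstraction of H-3, geminal to the acyloxy group, is disfavoured.

Compound list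
1 | (2E,6E)-farnesol | CC(C)=CCC/C(C)=C/CC/C(C)=C/CO | starting material
2 | (2E,6E)-farnesyl bromide | CC(C)=CCC/C(C)=C/CC/C(C)=C/CBr | intermediate
3 | (2E,6E)-farnesyl diphosphate (drawn as free acid, used as trisammonium salt) | CC(C)=CCC/C(C)=C/CC/C(C)=C/COP(=O)(O)OP(=O)(O)O | intermediate
4 | (+)-(R)-germacrene A, (1(10)E,4E)-germacra-1(10),4,11-triene, C7 as in 5, enzyme-bound | C/C1=C\CC/C(C)=C/C[C@H](C(C)=C)CC1 | intermediate
5 | (+)-β-selinene, (4aR,7R,8aS)-eudesma-4(15),11-diene, H-5α, 7β-isopropenyl, 10β-methyl | C=C(C)[C@@H]1CC[C@@]2(C)CCCC(=C)[C@@H]2C1 | intermediate
6 | 12-lithio-β-selinene (2-substituted allyllithium, TMEDA complex) | [Li]CC(=C)[C@@H]1CC[C@@]2(C)CCCC(=C)[C@@H]2C1 | intermediate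
7 | dimethyl β-selinen-12-ylboronate | COB(OC)CC(=C)[C@@H]1CC[C@@]2(C)CCCC(=C)[C@@H]2C1 | intermediate
8 | β-costol, eudesma-4(15),11(13)-dien-12-ol | C=C(CO)[C@@H]1CC[C@@]2(C)CCCC(=C)[C@@H]2C1 | intermediate
9 | β-costal, eudesma-4(15),11(13)-dien-12-al | C=C(C=O)[C@@H]1CC[C@@]2(C)CCCC(=C)[C@@H]2C1 | intermediate
10 | β-costic acid, eudesma-4(15),11(13)-dien-12-oic acid | C=C(C(=O)O)[C@@H]1CC[C@@]2(C)CCCC(=C)[C@@H]2C1 | intermediate
11 | methyl β-costate, methyl eudesma-4(15),11(13)-dien-12-oate | C=C(C(=O)OC)[C@@H]1CC[C@@]2(C)CCCC(=C)[C@@H]2C1 | intermediate
12 | methyl isocostate, methyl eudesma-4,11(13)-dien-12-oate | C=C(C(=O)OC)[C@@H]1CC[C@@]2(C)CCCC(C)=C2C1 | intermediate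
13 | methyl 3-oxoeudesma-4,11(13)-dien-12-oate | C=C(C(=O)OC)[C@@H]1CC[C@@]2(C)CCC(=O)C(C)=C2C1 | intermediate
14 | methyl 3β-hydroxyeudesma-4,11(13)-dien-12-oate | C=C(C(=O)OC)[C@@H]1CC[C@@]2(C)CC[C@H](O)C(C)=C2C1 | intermediate
15 | angelic acid, (Z)-2-methylbut-2-enoic acid | C/C=C(/C)C(=O)O | starting material
16 | angelic 2,4,6-trichlorobenzoic anhydride | C/C=C(/C)C(=O)OC(=O)c1c(Cl)cc(Cl)cc1Cl | intermediate
17 | methyl 3β-angeloyloxyeudesma-4,11(13)-dien-12-oate | C=C(C(=O)OC)[C@@H]1CC[C@@]2(C)CC[C@H](OC(=O)/C(C)=C\C)C(C)=C2C1 | intermediate
18 | methyl 3β-angeloyloxy-5α-hydroperoxyeudesma-4(15),11(13)-dien-12-oate (CNP0137897.1) | C=C(C(=O)OC)[C@@H]1CC[C@@]2(C)CC[C@H](OC(=O)/C(C)=C\C)C(=C)[C@]2(OO)C1 | target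

Total step count: 11. Longest linear sequence: 11 steps (1 to 18); angelic acid 15 enters in step 10.

Steps most likely to fail

Step 3. The cyclase may release the ten-membered intermediate before the second closure, remove the last proton from C3 or C5 and not from C15, or turn over too slowly on a preparative scale. The fallback sets out from 3: the diphosphate is given to a (+)-germacrene A synthase (MgCl2, buffer, 30 °C, pentane overlay), an enzyme type that stops after the C6–C7 closure, and (R)-germacrene A 4 is collected cold. Stirring 4 in pentane with acidic silica gel then closes the C5–C10 bond chemically, a known acid-induced germacrene-to-selinene cyclisation through the same chair–chair conformer. β-Selinene is separated from its ring A double-bond isomers on AgNO3-impregnated silica, and the route is rejoined at 5. No compound outside the list is made (F0).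

Step 4. Deprotonation may occur at the ring allylic methylene C3 in competition with C12, or metalation may stay incomplete, leading to regioisomeric alcohols that are hard to separate. The fallback sets out from 5 and oxidises the side chain by an ene/[2,3]-sigmatropic sequence instead of by deprotonation (SeO2 cat., t-BuOOH, CH2Cl2, rt), which takes the isopropenyl methyl directly to aldehyde 9. Material hydroxylated at C3 is more polar and is removed by chromatography. The route is rejoined at 9, which enters the chlorite stage of step 5. No compound outside the list is made (F0).

Step 8. Hydrogen abstraction may occur at C6 or at the C15 methyl instead of C3, or the enone may be oxidised further to an ene-dione. The fallback sets out from 11, before the ring alkene is moved, where C3 is the only allylic methylene of the only electron-rich alkene. Hydroxylation with SeO2 (cat.) and t-BuOOH should give methyl 3α-hydroxyeudesma-4(15),11(13)-dien-12-oate F1 (axial alcohol expected; the centre is erased next). Dess–Martin oxidation should then give the α-methylene ketone methyl 3-oxoeudesma-4(15),11(13)-dien-12-oate F2. A rhodium-hydride double-bond migration (RhCl3·3H2O cat., EtOH, 70 °C), a known exo-to-endo enone isomerisation driven by the tetrasubstituted conjugated product, should move the alkene into the ring. This last stage carries its own risk, since the α-methylene ester can migrate under the same catalyst, so it is stopped as soon as F2 is consumed. The route is rejoined at 13, and step 7 is bypassed as well.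

Further compounds
F0 | step 3 | none | none
F0 | step 4 | none | none
F1 | step 8 | methyl 3α-hydroxyeudesma-4(15),11(13)-dien-12-oate | C=C(C(=O)OC)[C@@H]1CC[C@@]2(C)CC[C@@H](O)C(=C)[C@@H]2C1
F2 | step 8 | methyl 3-oxoeudesma-4(15),11(13)-dien-12-oate | C=C(C(=O)OC)[C@@H]1CC[C@@]2(C)CCC(=O)C(=C)[C@@H]2C1
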